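**Plan**
- Retrosynthetic cuts, in order: the tert-butyl ester of the acid; the two hydrogens at C3 and the exocyclic CH2 (back to an alkylidene lactone); lactone O1–C2 and C2–C3 (CO removed, leaving a but-3-yn-1-ol); the alkyne–pyrone C4 bond; pyrone O1–C2 and C5–C6 (back to acetoacetate and oxalate).
- Enabling feature: lactone C2 with its two oxygens is one CO set between the C5 hydroxyl and C3, and C3 plus the exocyclic CH2 are the two carbons of an alkyne sitting on pyrone C4.
- Forward order: veratraldehyde and malonate give a prochiral diol, which is taken to alkynol 9. The pyrone ring is closed first and activated as triflate 14. The fragments are joined at the alkyne, the butyrolactone ring closes last by carbonylation, then reduction and ester cleavage follow.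
- Stereochemistry: C4 comes from lipase desymmetrisation of the prochiral diol and is carried through. C3 is set by base equilibration to the trans lactone after conjugate reduction.

Key step: step 12

Assumption: lipase PS is taken to acetylate diol 5 on the enantiotopic arm that gives the (R)-monoacetate 6, the sense assumed here for 2-arylmethylpropane-1,3-diols.

**Step 1**
Reactants: 1 veratraldehyde; 2 diethyl malonate
Product: 3 diethyl 2-(3,4-dimethoxybenzylidene)malonate
Conditions: piperidine (cat.), AcOH (cat.), toluene, reflux, Dean–Stark trap
Reagents that add atoms: none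
Why: Knoevenagel condensation of the non-enolisable aryl aldehyde with the malonate is driven to completion by azeotropic removal of water.

**Step 2**
Reactants: 3 diethyl 2-(3,4-dimethoxybenzylidene)malonate
Product: 4 diethyl 2-(3,4-dimethoxybenzyl)malonate
Conditions: H2 (1 atm), 10% Pd/C, EtOAc, rt
Reagents that add atoms: none
Why: Heterogeneous catalytic hydrogenation saturates the electron-poor benzylidene double bond without touching the esters or aryl ethers.

**Step 3**
Reactants: 4 diethyl 2-(3,4-dimethoxybenzyl)malonate
Product: 5 2-(3,4-dimethoxybenzyl)propane-1,3-diol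
Conditions: LiAlH4, THF, 0 °C to reflux; aqueous NaOH work-up
Reagents that add atoms: none
Why: Hydride reduction of both ester groups with LiAlH4 is the standard conversion of a substituted malonate into the prochiral propane-1,3-diol.

**Step 4**
Reactants: 5 2-(3,4-dimethoxybenzyl)propane-1,3-diol
Product: 6 (2R)-2-(3,4-dimethoxybenzyl)-3-hydroxypropyl acetate
Conditions: lipase PS (Burkholderia cepacia), vinyl acetate, iPr2O, rt
Reagents that add atoms: vinyl acetate, C=COC(C)=O
Why: Lipase-catalysed irreversible transesterification with the enol ester acylates one enantiotopic hydroxymethyl arm of the prochiral diol, so the stereocentre that becomes lactone C4 is set under enzyme control.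

**Step 5**
Reactants: 6 (2R)-2-(3,4-dimethoxybenzyl)-3-hydroxypropyl acetate
Product: 7 (2S)-2-(3,4-dimethoxybenzyl)-3-oxopropyl acetate
Conditions: Dess–Martin periodinane, CH2Cl2, 0 °C to rt; used crude
Reagents that add atoms: none
Why: Dess–Martin oxidation gives the aldehyde under neutral, base-free conditions, so neither enolisation of the new α-stereocentre nor β-elimination of acetate is invited (the descriptor changes only through the priority switch).

**Step 6**
Reactants: 7 (2S)-2-(3,4-dimethoxybenzyl)-3-oxopropyl acetate
Product: 8 (2R)-4,4-dibromo-2-(3,4-dimethoxybenzyl)but-3-en-1-yl acetate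
Conditions: CBr4, PPh3, Zn dust, CH2Cl2, rt (ylide pre-formed); then 7, 0 °C to rt
Reagents that add atoms: carbon tetrabromide, BrC(Br)(Br)Br
Why: Ramirez dibromo-olefination (first stage of the Corey–Fuchs reaction) with the zinc-generated ylide is a base-free Wittig-type reaction that turns the aldehyde carbon into a configurationally safe sp2 centre.

**Step 7**
Reactants: 8 (2R)-4,4-dibromo-2-(3,4-dimethoxybenzyl)but-3-en-1-yl acetate
Product: 9 (2R)-2-(3,4-dimethoxybenzyl)but-3-yn-1-ol
Conditions: n-BuLi (5 equiv), THF, −78 °C to 0 °C; aqueous NH4Cl
Reagents that add atoms: none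
Why: In the second stage of the Corey–Fuchs reaction, bromine–lithium exchange and a Fritsch–Buttenberg–Wiechell-type 1,2-shift give the lithium acetylide while excess n-BuLi removes the acetate by double addition, so the quench frees alkyne and alcohol together and leaves the non-acidic propargylic stereocentre untouched.

**Step 8**
Reactants: 10 methyl acetoacetate; 11 di-tert-butyl oxalate
Product: 12 1-tert-butyl 6-methyl 2,4-dioxohexanedioate
Conditions: NaH, then n-BuLi, THF, 0 °C (dianion, 2 equiv); 11, −78 °C to 0 °C; cold 1 M HCl
Reagents that add atoms: none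
Why: The acetoacetate dianion reacts at its more nucleophilic terminal carbon in a Claisen-type acylation with the strongly electrophilic oxalate diester, and the product is shielded from further attack as its enolate.

**Step 9**
Reactants: 12 1-tert-butyl 6-methyl 2,4-dioxohexanedioate
Product: 13 tert-butyl 4-hydroxy-2-oxo-2H-pyran-6-carboxylate
Conditions: DBU, toluene, rt to 60 °C; aqueous citric acid
Reagents that add atoms: none
Why: Base-mediated lactonisation of the 3,5-diketo ester, with the enol oxygen of the ketone next to the tert-butyl ester attacking the methyl ester, is the standard closure to a 4-hydroxy-2-pyrone and spares the hindered tert-butyl ester.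

**Step 10**
Reactants: 13 tert-butyl 4-hydroxy-2-oxo-2H-pyran-6-carboxylate
Product: 14 tert-butyl 2-oxo-4-(trifluoromethanesulfonyloxy)-2H-pyran-6-carboxylate
Conditions: Tf2O, Et3N, CH2Cl2, −78 °C
Reagents that add atoms: trifluoromethanesulfonic anhydride, O=S(=O)(OS(=O)(=O)C(F)(F)F)C(F)(F)F
Why: O-Sulfonylation of the vinylogous acid at its 4-oxygen with Tf2O and an amine base gives the pyron-4-yl triflate without any acid that would endanger the tert-butyl ester.

**Step 11**
Reactants: 9 (2R)-2-(3,4-dimethoxybenzyl)but-3-yn-1-ol; 14 tert-butyl 2-oxo-4-(trifluoromethanesulfonyloxy)-2H-pyran-6-carboxylate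
Product: 15 tert-butyl 4-[(3R)-3-(3,4-dimethoxybenzyl)-4-hydroxybut-1-yn-1-yl]-2-oxo-2H-pyran-6-carboxylate
Conditions: Pd(PPh3)2Cl2 (cat.), CuI (cat.), Et3N, THF, rt
Reagents that add atoms: none
Why: Sonogashira coupling of the terminal alkyne with the electron-poor vinylogous acyl triflate should run at room temperature through fast oxidative addition to zerovalent palladium, tolerates the free primary alcohol and leaves the propargylic stereocentre alone.

**Step 12**
Reactants: 15 tert-butyl 4-[(3R)-3-(3,4-dimethoxybenzyl)-4-hydroxybut-1-yn-1-yl]-2-oxo-2H-pyran-6-carboxylate; 16 carbon monoxide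
Product: 17 tert-butyl 4-{(E)-[(4R)-4-(3,4-dimethoxybenzyl)-2-oxodihydrofuran-3(2H)-ylidene]methyl}-2-oxo-2H-pyran-6-carboxylate
Conditions: PdCl2 (cat.), PPh3, anhydrous SnCl2, CO (7 atm), MeCN, 70 °C
Reagents that add atoms: none
Why: The primary hydroxyl of 15 attacks CO bound to divalent palladium to give an alkoxycarbonylpalladium chloride, this inserts the tethered alkyne in a syn fashion, and protonolysis of the vinylpalladium by the HCl released returns PdCl2, so palladium stays divalent and no oxidant is needed. The closest known reaction type is the palladium-catalysed cyclocarbonylation of but-3-yn-1-ols to α-methylene and (E)-α-alkylidene γ-butyrolactones with PdCl2, PPh3 and SnCl2. The lactone ring closes 5-exo-dig, with O1–C2 formed from hydroxyl and CO and C2–C3 formed from the acyl carbon and the proximal alkyne carbon. No stereocentre is created: C4 is carried unchanged from 9, and the (E) geometry follows from syn acylpalladation and retentive protonolysis. The step needs exo closure to win over six-membered endo closure, and the two-atom tether secures this because a syn endo insertion would place a trans double bond in a six-membered ring, so the polarisation of the alkyne by the electron-poor pyrone has no say in the regiochemistry. The neutral to weakly acidic medium should spare the tert-butyl ester and gives no base that could move the new alkene into the ring and erase C4.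

**Step 13**
Reactants: 17 tert-butyl 4-{(E)-[(4R)-4-(3,4-dimethoxybenzyl)-2-oxodihydrofuran-3(2H)-ylidene]methyl}-2-oxo-2H-pyran-6-carboxylate
Product: 19 tert-butyl 4-{[(3R,4R)-4-(3,4-dimethoxybenzyl)-2-oxotetrahydrofuran-3-yl]methyl}-2-oxo-2H-pyran-6-carboxylate, via cis-lactone ester 18 (not isolated)
Conditions: [(Ph3P)CuH]6, H2O (few equiv), toluene, rt; then DBU (cat.), 50 °C
Reagents that add atoms: none
Why: Conjugate (1,4) reduction by the copper hydride places hydride on the exocyclic β-carbon of the s-cis-locked alkylidene lactone, a far better acceptor than the quasi-aromatic and more substituted pyrone, and after protonation of the enolate the amidine base, added only once 17 is consumed so that the alkene cannot migrate into the ring, epimerises C3 through the lactone enolate to the thermodynamically preferred trans arrangement relative to the fixed C4 substituent.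

**Step 14**
Reactants: 19 tert-butyl 4-{[(3R,4R)-4-(3,4-dimethoxybenzyl)-2-oxotetrahydrofuran-3-yl]methyl}-2-oxo-2H-pyran-6-carboxylate
Product: 20 4-{[(3R,4R)-4-(3,4-dimethoxybenzyl)-2-oxotetrahydrofuran-3-yl]methyl}-2-oxo-2H-pyran-6-carboxylic acid
Conditions: TFA, CH2Cl2, 0 °C to rt
Reagents that add atoms: none
Why: Acidolysis of the tert-butyl ester with TFA, with loss of the tert-butyl cation as 2-methylpropene, unmasks the acid under conditions that neither open the lactone or the pyrone nor epimerise C3.

**Compound list**
1 | veratraldehyde (3,4-dimethoxybenzaldehyde) | COc1ccc(C=O)cc1OC | starting material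
2 | diethyl malonate | CCOC(=O)CC(=O)OCC | starting material
3 | diethyl 2-(3,4-dimethoxybenzylidene)malonate | CCOC(=O)C(=Cc1ccc(OC)c(OC)c1)C(=O)OCC | intermediate
4 | diethyl 2-(3,4-dimethoxybenzyl)malonate | CCOC(=O)C(Cc1ccc(OC)c(OC)c1)C(=O)OCC | intermediate
5 | 2-(3,4-dimethoxybenzyl)propane-1,3-diol | COc1ccc(CC(CO)CO)cc1OC | intermediate
6 | (2R)-2-(3,4-dimethoxybenzyl)-3-hydroxypropyl acetate | COc1ccc(C[C@@H](COC(C)=O)CO)cc1OC | intermediate
7 | (2S)-2-(3,4-dimethoxybenzyl)-3-oxopropyl acetate | COc1ccc(C[C@@H](COC(C)=O)C=O)cc1OC | intermediate
8 | (2R)-4,4-dibromo-2-(3,4-dimethoxybenzyl)but-3-en-1-yl acetate | COc1ccc(C[C@@H](COC(C)=O)C=C(Br)Br)cc1OC | intermediate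
9 | (2R)-2-(3,4-dimethoxybenzyl)but-3-yn-1-ol | COc1ccc(C[C@@H](CO)C#C)cc1OC | intermediate
10 | methyl acetoacetate | CC(=O)CC(=O)OC | starting material
11 | di-tert-butyl oxalate | CC(C)(C)OC(=O)C(=O)OC(C)(C)C | starting material
12 | 1-tert-butyl 6-methyl 2,4-dioxohexanedioate | COC(=O)CC(=O)CC(=O)C(=O)OC(C)(C)C | intermediate
13 | tert-butyl 4-hydroxy-2-oxo-2H-pyran-6-carboxylate | CC(C)(C)OC(=O)c1cc(O)cc(=O)o1 | intermediate
14 | tert-butyl 2-oxo-4-(trifluoromethanesulfonyloxy)-2H-pyran-6-carboxylate | CC(C)(C)OC(=O)c1cc(OS(=O)(=O)C(F)(F)F)cc(=O)o1 | intermediate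
15 | tert-butyl 4-[(3R)-3-(3,4-dimethoxybenzyl)-4-hydroxybut-1-yn-1-yl]-2-oxo-2H-pyran-6-carboxylate | COc1ccc(C[C@@H](CO)C#Cc2cc(C(=O)OC(C)(C)C)oc(=O)c2)cc1OC | intermediate
16 | carbon monoxide | [C-]#[O+] | starting material
17 | tert-butyl 4-{(E)-[(4R)-4-(3,4-dimethoxybenzyl)-2-oxodihydrofuran-3(2H)-ylidene]methyl}-2-oxo-2H-pyran-6-carboxylate | COc1ccc(C[C@H]2COC(=O)/C2=C/c3cc(C(=O)OC(C)(C)C)oc(=O)c3)cc1OC | intermediate
18 | tert-butyl 4-{[(3S,4R)-4-(3,4-dimethoxybenzyl)-2-oxotetrahydrofuran-3-yl]methyl}-2-oxo-2H-pyran-6-carboxylate (cis lactone) | COc1ccc(C[C@H]2COC(=O)[C@H]2Cc2cc(C(=O)OC(C)(C)C)oc(=O)c2)cc1OC | intermediate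
19 | tert-butyl 4-{[(3R,4R)-4-(3,4-dimethoxybenzyl)-2-oxotetrahydrofuran-3-yl]methyl}-2-oxo-2H-pyran-6-carboxylate (trans lactone) | COc1ccc(C[C@H]2COC(=O)[C@@H]2Cc2cc(C(=O)OC(C)(C)C)oc(=O)c2)cc1OC | intermediate
20 | 4-{[(3R,4R)-4-(3,4-dimethoxybenzyl)-2-oxotetrahydrofuran-3-yl]methyl}-2-oxo-2H-pyran-6-carboxylic acid | COc1ccc(C[C@H]2COC(=O)[C@@H]2Cc2cc(C(=O)O)oc(=O)c2)cc1OC | target

**Step count**
Total: 14 steps. Longest linear sequence: 11 steps (steps 1–7, then 11–14); the pyrone branch (steps 8–10) joins at step 11.

**Steps most likely to fail**

Step 12. The internal, electron-poor alkyne may insert too slowly into the alkoxycarbonyl–palladium bond. Lewis-acid cleavage of the tert-butyl ester, or migration of the new double bond into the lactone ring with loss of C4, could then compete. The fallback carbonylates before the coupling and sets out from 9. Under the same PdCl2, PPh3, SnCl2 and CO conditions the terminal alkynol, the standard substrate class for this cyclocarbonylation, should give (4R)-4-(3,4-dimethoxybenzyl)-3-methylidenedihydrofuran-2(3H)-one F1. A Mizoroki–Heck arylation of its exocyclic methylene with triflate 14 (Pd(OAc)2, PPh3, NaHCO3, Bu4NCl, DMF, 60 °C), with β-hydride elimination toward the new pyronylmethyl carbon, would then return to the route at 17.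

Step 13. Hydride may be transferred to the pyrone ring instead of the exocyclic alkene, or the pyrone may degrade during the base equilibration. The fallback sets out from 17 and replaces nucleophilic hydride by chelation-directed homogeneous hydrogenation (H2, [Rh(nbd)(dppb)]BF4, CH2Cl2, rt). The cationic rhodium binds the lactone carbonyl and the s-cis exocyclic alkene, an arrangement the ring-locked pyrone alkenes cannot offer. Delivery of hydrogen from the face opposite the C4 substituent should give the cis lactone 18, which a short DBU treatment epimerises so that the route is rejoined at 19. This fallback makes no compound outside the list (F0).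

Step 8. The dianion may attack a second time, at the α-keto ester of the product or at the second ester group of the oxalate, or proton transfer may stall the acylation. The fallback sets out from 11 and uses commercial 2,2,6-trimethyl-4H-1,3-dioxin-4-one as the acetoacetate equivalent. Its lithium dienolate (LDA, THF, −78 °C) is acylated at the exocyclic carbon by 11 to give tert-butyl 3-(2,2-dimethyl-4-oxo-4H-1,3-dioxin-6-yl)-2-oxopropanoate F2. Heating F2 in toluene at reflux expels acetone by retro-[4+2] cleavage, and the acylketene is trapped by the enol oxygen of the keto ester, which closes the pyrone and comes back to the route at 13.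

**Further compounds**
F1 | step 12 | (4R)-4-(3,4-dimethoxybenzyl)-3-methylidenedihydrofuran-2(3H)-one | COc1ccc(C[C@H]2COC(=O)C2=C)cc1OC
F0 | step 13 | none | none
F2 | step 8 | tert-butyl 3-(2,2-dimethyl-4-oxo-4H-1,3-dioxin-6-yl)-2-oxopropanoate | CC1(C)OC(CC(=O)C(=O)OC(C)(C)C)=CC(=O)O1
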